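**Retrosynthetic overview**
1. Target 27 ⇐ desilylation of 26 ⇐ bis-tigloylation of epoxy triol 24 ⇐ C4–OH-directed reduction of ketone 23 ⇐ reductive opening of epoxy isoxazoline 21 ⇐ C10–OH-directed epoxidation of 20.
2. Key disconnection: the C5–C6 and C4–O bonds are made in one intramolecular nitrile oxide–alkene cycloaddition (18 → 20), which closes the seven-membered carbocycle and the isoxazoline together on a preformed cyclopentene.
3. Cyclopentene 16 ⇐ ring-closing metathesis of diene 15; C2 carbinol ⇐ asymmetric 2-isopropylallylboration of aldehyde 9; C1 (quaternary) and C10 ⇐ iridium-catalysed tert-(hydroxy)prenylation of Z-allylic alcohol 5 with isoprene monoxide.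
4. Z-Allylic alcohol 5 ⇐ but-2-yn-1-ol by trans-hydroalumination/iodination and Negishi coupling.
5. Ring order: five-membered ring (step 7), then seven-membered ring plus isoxazoline (step 9), then epoxide (step 10).

Numbering used in names and explanations: daucane numbering (C1 = methyl-bearing ring-fusion carbon; C2, C3, C4 = rest of the five-membered ring, isopropyl on C4; C5 = ring-fusion CH; C6–C10 = seven-membered ring, methyl on C8), also for the corresponding carbons of open-chain intermediates.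

Assumption: the enantiomer of Tol-BINAP (step 3) and of the isopinocampheyl reagent (step 5) is assigned by analogy with simple aldehydes; if a model run shows the opposite carbinol, the antipodal reagent is used with no other change.

**Step 1**
Reactants: 1 but-2-yn-1-ol
Product: 3 (Z)-3-iodobut-2-en-1-ol, via cyclic alkenylaluminate 2 (not isolated)
Conditions: NaAlH2(OCH2CH2OMe)2, THF, 0 °C to rt; then I2, −78 °C
Reagents that add atoms: iodine, II
Why: Hydroxyl-directed trans-hydroalumination of the propargylic alcohol (hydride to C9, aluminium to C8 in a five-membered alkoxyaluminate) followed by iodinolysis with retention gives only the Z-iodoalkene, which fixes the later C8=C9 geometry.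

**Step 2**
Reactants: 3 (Z)-3-iodobut-2-en-1-ol; 4 (1,3-dioxolan-2-ylmethyl)zinc bromide
Product: 5 (Z)-4-(1,3-dioxolan-2-yl)-3-methylbut-2-en-1-ol
Conditions: Pd(PPh3)4 (5 mol %), THF, 50 °C
Reagents that add atoms: none
Why: Negishi cross-coupling of the alkenyl iodide with the sp3 organozinc reagent proceeds with retention of alkene geometry and tolerates the free hydroxyl, adding C7 and C6 with C6 masked as an acetal.

**Step 3**
Reactants: 5 (Z)-4-(1,3-dioxolan-2-yl)-3-methylbut-2-en-1-ol; 6 2-methyl-2-vinyloxirane (isoprene monoxide, racemic)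
Product: 7 (2S,3S,4Z)-6-(1,3-dioxolan-2-yl)-2-ethenyl-2,5-dimethylhex-4-ene-1,3-diol
Conditions: Ir(η3-C3H5)[(R)-Tol-BINAP](C,O-4-cyano-3-nitrobenzoate) (5 mol %), K3PO4 (5 mol %), THF, 60 °C
Reagents that add atoms: none
Why: Iridium-catalysed transfer-hydrogenative tert-(hydroxy)prenylation (Krische type), in which dehydrogenation of 5 gives the Z-enal and an iridium hydride that opens 6 to an (E)-σ-allyl iridium species whose chair-like addition forms the C1–C10 bond with the carbinol oxygen anti to CH2OH, so that the quaternary C1 and C10 are set together under control of the (R)-ligand.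

**Step 4**
Reactants: 7 (2S,3S,4Z)-6-(1,3-dioxolan-2-yl)-2-ethenyl-2,5-dimethylhex-4-ene-1,3-diol
Product: 9 (2R,3S,4Z)-6-(1,3-dioxolan-2-yl)-2-ethenyl-2,5-dimethyl-3-(triethylsilyloxy)hex-4-enal, via hydroxy aldehyde 8 (not isolated)
Conditions: PhI(OAc)2, TEMPO (10 mol %), CH2Cl2, rt; then imidazole, Et3SiCl, 0 °C
Reagents that add atoms: chlorotriethylsilane, CC[Si](Cl)(CC)CC
Why: The oxoammonium (TEMPO) oxidation is selective for the primary hydroxyl over the hindered secondary allylic one, and the β-hydroxy aldehyde, which has no α-hydrogen and cannot dehydrate, is silylated in the same flask so that O10 is differentiated from the hydroxyl formed next.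

**Step 5**
Reactants: 9 (2R,3S,4Z)-6-(1,3-dioxolan-2-yl)-2-ethenyl-2,5-dimethyl-3-(triethylsilyloxy)hex-4-enal; 10 2,3-dimethylbut-1-ene
Product: 14 (4S,5S,6S,7Z)-9-(1,3-dioxolan-2-yl)-5-ethenyl-5,8-dimethyl-2-(propan-2-yl)-6-(triethylsilyloxy)nona-1,7-dien-4-ol, via allylpotassium 11 (not isolated), via allylborane 12 (not isolated), via borinate 13 (not isolated)
Conditions: 10, n-BuLi, KOtBu, THF, −78 to −45 °C; (−)-Ipc2BOMe [from (+)-α-pinene], −78 °C; BF3·OEt2; 9, −78 °C; then NaOH, H2O2, rt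
Reagents that add atoms: none
Why: Brown asymmetric allylboration with a 2-substituted allyl reagent made by kinetic metalation of the allylic methyl group of 10, in which the chair-like transition state of the isopinocampheylborane overrides the weak bias of the α-quaternary aldehyde and sets C2 as S (1,3-anti to the C10 silyloxy group).

**Step 6**
Reactants: 14 (4S,5S,6S,7Z)-9-(1,3-dioxolan-2-yl)-5-ethenyl-5,8-dimethyl-2-(propan-2-yl)-6-(triethylsilyloxy)nona-1,7-dien-4-ol
Product: 15 tert-butyl{[(4S,5S,6S,7Z)-9-(1,3-dioxolan-2-yl)-5-ethenyl-5,8-dimethyl-2-(propan-2-yl)-6-(triethylsilyloxy)nona-1,7-dien-4-yl]oxy}dimethylsilane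
Conditions: t-BuMe2SiCl, imidazole, DMAP (cat.), DMF, 50 °C
Reagents that add atoms: tert-butyldimethylsilyl chloride, CC(C)(C)[Si](C)(C)Cl
Why: Standard silylation of the only free hydroxyl under non-acidic conditions leaves the dioxolane and the triethylsilyl ether intact and gives a C2 ether that lasts until the final step.

**Step 7**
Reactants: 15 tert-butyl{[(4S,5S,6S,7Z)-9-(1,3-dioxolan-2-yl)-5-ethenyl-5,8-dimethyl-2-(propan-2-yl)-6-(triethylsilyloxy)nona-1,7-dien-4-yl]oxy}dimethylsilane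
Product: 16 (1S,5S)-5-(tert-butyldimethylsilyloxy)-1-[(1S,2Z)-4-(1,3-dioxolan-2-yl)-3-methyl-1-(triethylsilyloxy)but-2-en-1-yl]-1-methyl-3-(propan-2-yl)cyclopent-2-ene
Conditions: second-generation Grubbs catalyst (10 mol %), toluene, 80 °C
Reagents that add atoms: none
Why: Ring-closing metathesis between the vinyl group on C1 and the 1,1-disubstituted alkene closes the five-membered ring (C4=C5) with loss of ethene, the trisubstituted C8=C9 alkene reacting far more slowly.

**Step 8**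
Reactants: 16 (1S,5S)-5-(tert-butyldimethylsilyloxy)-1-[(1S,2Z)-4-(1,3-dioxolan-2-yl)-3-methyl-1-(triethylsilyloxy)but-2-en-1-yl]-1-methyl-3-(propan-2-yl)cyclopent-2-ene
Product: 18 (3Z,5S)-5-[(1R,5S)-5-(tert-butyldimethylsilyloxy)-1-methyl-3-(propan-2-yl)cyclopent-2-en-1-yl]-5-hydroxy-3-methylpent-3-enal oxime (E/Z at C=N), via hydroxy aldehyde 17 (not isolated)
Conditions: HCl (0.5 M aq.), THF, rt; then NH2OH·HCl, NaOAc, 40 °C
Reagents that add atoms: hydroxylamine hydrochloride, NO.Cl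
Why: Mild aqueous acid cleaves the triethylsilyl ether and the dioxolane but not the hindered tert-butyldimethylsilyl ether, and the liberated aldehyde, held as its six-membered lactol with O10 so that the β,γ-alkene does not migrate, is condensed to the oxime.

**Step 9**
Reactants: 18 (3Z,5S)-5-[(1R,5S)-5-(tert-butyldimethylsilyloxy)-1-methyl-3-(propan-2-yl)cyclopent-2-en-1-yl]-5-hydroxy-3-methylpent-3-enal oxime
Product: 20 (1R,2S,4R,5S,10S)-2-(tert-butyldimethylsilyloxy)-10-hydroxydauc-8-ene-fused Δ2-isoxazoline (C6=N–O–C4), via nitrile oxide 19 (not isolated)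
Conditions: PhI(OAc)2, CF3CO2H (cat.), MeOH, 0 °C, slow addition (final 2 mM)
Reagents that add atoms: none
Why: Intramolecular nitrile oxide–alkene [3+2] cycloaddition, in which the nitrile oxide can reach the cyclopentene only from the face carrying the C10 tether, so that C6–C5 and O–C4 form suprafacially on that face, closing the cis-fused seven-membered ring and the isoxazoline at once and fixing C5 (H cis to the C1 methyl) and C4 (oxygen syn to C6, isopropyl cis to the methyl).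

**Step 10**
Reactants: 20 (1R,2S,4R,5S,10S)-2-(tert-butyldimethylsilyloxy)-10-hydroxydauc-8-ene-fused Δ2-isoxazoline
Product: 21 (1R,2S,4R,5S,8S,9R,10R)-2-(tert-butyldimethylsilyloxy)-8,9-epoxy-10-hydroxydaucane-fused Δ2-isoxazoline (C6=N–O–C4)
Conditions: VO(acac)2 (5 mol %), t-BuOOH, CH2Cl2, 0 °C to rt
Reagents that add atoms: tert-butyl hydroperoxide, CC(C)(C)OO
Why: Hydroxyl-directed vanadium-catalysed epoxidation, in which the C10 hydroxyl, the only free one, binds the vanadium peroxide and delivers oxygen to the adjacent trisubstituted alkene on its own face, giving the cis epoxy alcohol (C8 S, C9 R) as expected for a cycloheptenol.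

**Step 11**
Reactants: 21 (1R,2S,4R,5S,8S,9R,10R)-2-(tert-butyldimethylsilyloxy)-8,9-epoxy-10-hydroxydaucane-fused Δ2-isoxazoline
Product: 23 (1R,2S,4R,5R,8S,9R,10R)-2-(tert-butyldimethylsilyloxy)-8,9-epoxy-4,10-dihydroxydaucan-6-one, via hydroxy imine 22 (not isolated)
Conditions: Raney Ni, H2 (1 atm), B(OH)3, MeOH/H2O (5:1), rt
Reagents that add atoms: water, O
Why: Hydrogenolysis of the isoxazoline N–O bond and boric acid-buffered hydrolysis of the resulting imine unmask the aldol (C6 ketone, tertiary C4 hydroxyl) without touching C4 or C5, the buffer suppressing retro-aldol cleavage and β-elimination of the epoxide.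

**Step 12**
Reactants: 23 (1R,2S,4R,5R,8S,9R,10R)-2-(tert-butyldimethylsilyloxy)-8,9-epoxy-4,10-dihydroxydaucan-6-one
Product: 24 (1R,2S,4R,5S,6S,8S,9R,10R)-2-(tert-butyldimethylsilyloxy)-8,9-epoxydaucane-4,6,10-triol
Conditions: Me4NBH(OAc)3, MeCN/AcOH, −30 to 0 °C
Reagents that add atoms: none
Why: Evans–Saksena directed reduction, in which the tertiary C4 hydroxyl exchanges onto boron and delivers hydride intramolecularly to the C6 ketone from its own face, giving the 1,3-anti diol (C6 S).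

**Step 13**
Reactants: 24 (1R,2S,4R,5S,6S,8S,9R,10R)-2-(tert-butyldimethylsilyloxy)-8,9-epoxydaucane-4,6,10-triol; 25 (E)-2-methylbut-2-enoyl chloride (tigloyl chloride)
Product: 26 (1R,2S,4R,5S,6S,8S,9R,10R)-2-(tert-butyldimethylsilyloxy)-8,9-epoxy-4-hydroxydaucane-6,10-diyl bis[(E)-2-methylbut-2-enoate]
Conditions: 25 (5 equiv), pyridine, DMAP (cat.), CH2Cl2, 40 °C
Reagents that add atoms: none
Why: DMAP-catalysed acylation esterifies the two secondary hydroxyls (C6 and C10) while the tertiary C4 hydroxyl is unreactive and C2 is silylated, and the E geometry of the tigloyl group is the stable one and is retained.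

**Step 14**
Reactants: 26 (1R,2S,4R,5S,6S,8S,9R,10R)-2-(tert-butyldimethylsilyloxy)-8,9-epoxy-4-hydroxydaucane-6,10-diyl bis[(E)-2-methylbut-2-enoate]
Product: 27 (1S,2S,4R,5S,6S,8S,9R,10R)-8,9-epoxy-2,4-dihydroxydaucane-6,10-diyl bis[(E)-2-methylbut-2-enoate] (CNP0265715.1)
Conditions: HF·pyridine, pyridine, THF, 0 °C to rt
Reagents that add atoms: none
Why: Buffered fluoride desilylation removes the C2 silyl ether without opening the epoxide or cleaving or migrating the tiglates, giving the target with its eight stereocentres as set in steps 3, 5, 9, 10 and 12.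

**Compound list**
1 | but-2-yn-1-ol | CC#CCO | starting material
2 | sodium 2,2-bis(2-methoxyethoxy)-3-methyl-1-oxa-2-aluminacyclopent-3-en-2-uide (cyclic alkenylaluminate) | CC1=CCO[Al-]1(OCCOC)OCCOC.[Na+] | intermediate
3 | (Z)-3-iodobut-2-en-1-ol | C/C(I)=C/CO | intermediate
4 | (1,3-dioxolan-2-ylmethyl)zinc bromide | Br[Zn]CC1OCCO1 | starting material
5 | (Z)-4-(1,3-dioxolan-2-yl)-3-methylbut-2-en-1-ol | OC/C=C(/C)CC1OCCO1 | intermediate
6 | 2-methyl-2-vinyloxirane (isoprene monoxide, racemic) | CC1(C=C)CO1 | starting material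
7 | (2S,3S,4Z)-6-(1,3-dioxolan-2-yl)-2-ethenyl-2,5-dimethylhex-4-ene-1,3-diol | C1(OCCO1)C/C(C)=C\[C@H](O)[C@@](C)(C=C)CO | intermediate
8 | (2R,3S,4Z)-6-(1,3-dioxolan-2-yl)-2-ethenyl-3-hydroxy-2,5-dimethylhex-4-enal | C1(OCCO1)C/C(C)=C\[C@H](O)[C@@](C)(C=C)C=O | intermediate
9 | (2R,3S,4Z)-6-(1,3-dioxolan-2-yl)-2-ethenyl-2,5-dimethyl-3-(triethylsilyloxy)hex-4-enal | C1(OCCO1)C/C(C)=C\[C@H](O[Si](CC)(CC)CC)[C@@](C)(C=C)C=O | intermediate
10 | 2,3-dimethylbut-1-ene | CC(C)C(C)=C | starting material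
11 | (3-methyl-2-methylidenebutyl)potassium (2-isopropylallylpotassium) | [K+].[CH2-]C(=C)C(C)C | intermediate
12 | B-(3-methyl-2-methylidenebutyl)diisopinocampheylborane (isopinocampheyl groups from (+)-α-pinene) | CC(C)C(=C)CB([C@@H]1C[C@@H]2C[C@H]([C@H]1C)C2(C)C)[C@@H]1C[C@@H]2C[C@H]([C@H]1C)C2(C)C | intermediate
13 | diisopinocampheylborinate ester of alcohol 14 | C1(OCCO1)C/C(C)=C\[C@H](O[Si](CC)(CC)CC)[C@@](C)(C=C)[C@@H](OB([C@@H]1C[C@@H]2C[C@H]([C@H]1C)C2(C)C)[C@@H]1C[C@@H]2C[C@H]([C@H]1C)C2(C)C)CC(=C)C(C)C | intermediate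
14 | (4S,5S,6S,7Z)-9-(1,3-dioxolan-2-yl)-5-ethenyl-5,8-dimethyl-2-(propan-2-yl)-6-(triethylsilyloxy)nona-1,7-dien-4-ol | C1(OCCO1)C/C(C)=C\[C@H](O[Si](CC)(CC)CC)[C@@](C)(C=C)[C@@H](O)CC(=C)C(C)C | intermediate
15 | tert-butyl{[(4S,5S,6S,7Z)-9-(1,3-dioxolan-2-yl)-5-ethenyl-5,8-dimethyl-2-(propan-2-yl)-6-(triethylsilyloxy)nona-1,7-dien-4-yl]oxy}dimethylsilane | C1(OCCO1)C/C(C)=C\[C@H](O[Si](CC)(CC)CC)[C@@](C)(C=C)[C@@H](O[Si](C)(C)C(C)(C)C)CC(=C)C(C)C | intermediate
16 | (1S,5S)-5-(tert-butyldimethylsilyloxy)-1-[(1S,2Z)-4-(1,3-dioxolan-2-yl)-3-methyl-1-(triethylsilyloxy)but-2-en-1-yl]-1-methyl-3-(propan-2-yl)cyclopent-2-ene | C1(OCCO1)C/C(C)=C\[C@H](O[Si](CC)(CC)CC)[C@@]1(C)C=C(C(C)C)C[C@@H]1O[Si](C)(C)C(C)(C)C | intermediate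
17 | (3Z,5S)-5-[(1R,5S)-5-(tert-butyldimethylsilyloxy)-1-methyl-3-(propan-2-yl)cyclopent-2-en-1-yl]-5-hydroxy-3-methylpent-3-enal (in equilibrium with its lactol) | O=CC/C(C)=C\[C@H](O)[C@@]1(C)C=C(C(C)C)C[C@@H]1O[Si](C)(C)C(C)(C)C | intermediate
18 | oxime of 17 (E/Z at C=N) | ON=CC/C(C)=C\[C@H](O)[C@@]1(C)C=C(C(C)C)C[C@@H]1O[Si](C)(C)C(C)(C)C | intermediate
19 | nitrile oxide from 18: (3Z,5S)-5-[(1R,5S)-5-(tert-butyldimethylsilyloxy)-1-methyl-3-(propan-2-yl)cyclopent-2-en-1-yl]-5-hydroxy-3-methylpent-3-enenitrile oxide | [O-][N+]#CC/C(C)=C\[C@H](O)[C@@]1(C)C=C(C(C)C)C[C@@H]1O[Si](C)(C)C(C)(C)C | intermediate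
20 | (1R,2S,4R,5S,10S)-2-(tert-butyldimethylsilyloxy)-10-hydroxydauc-8-ene-fused Δ2-isoxazoline (C6=N–O–C4) | O1N=C2C/C(C)=C\[C@H](O)[C@@]3(C)[C@@H]2[C@]1(C(C)C)C[C@@H]3O[Si](C)(C)C(C)(C)C | intermediate
21 | (1R,2S,4R,5S,8S,9R,10R)-2-(tert-butyldimethylsilyloxy)-8,9-epoxy-10-hydroxydaucane-fused Δ2-isoxazoline (C6=N–O–C4) | O1N=C2C[C@]4(C)O[C@@H]4[C@H](O)[C@@]3(C)[C@@H]2[C@]1(C(C)C)C[C@@H]3O[Si](C)(C)C(C)(C)C | intermediate
22 | (1R,2S,4R,5S,8S,9R,10R)-2-(tert-butyldimethylsilyloxy)-8,9-epoxy-6-iminodaucane-4,10-diol | N=C1C[C@]2(C)O[C@@H]2[C@H](O)[C@@]2(C)[C@@H]1[C@](O)(C(C)C)C[C@@H]2O[Si](C)(C)C(C)(C)C | intermediate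
23 | (1R,2S,4R,5R,8S,9R,10R)-2-(tert-butyldimethylsilyloxy)-8,9-epoxy-4,10-dihydroxydaucan-6-one | O=C1C[C@]2(C)O[C@@H]2[C@H](O)[C@@]2(C)[C@@H]1[C@](O)(C(C)C)C[C@@H]2O[Si](C)(C)C(C)(C)C | intermediate
24 | (1R,2S,4R,5S,6S,8S,9R,10R)-2-(tert-butyldimethylsilyloxy)-8,9-epoxydaucane-4,6,10-triol | O[C@H]1C[C@]2(C)O[C@@H]2[C@H](O)[C@@]2(C)[C@@H]1[C@](O)(C(C)C)C[C@@H]2O[Si](C)(C)C(C)(C)C | intermediate
25 | (E)-2-methylbut-2-enoyl chloride (tigloyl chloride) | C/C=C(\C)C(Cl)=O | starting material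
26 | (1R,2S,4R,5S,6S,8S,9R,10R)-2-(tert-butyldimethylsilyloxy)-8,9-epoxy-4-hydroxydaucane-6,10-diyl bis[(E)-2-methylbut-2-enoate] | C/C=C(\C)C(=O)O[C@H]1C[C@]2(C)O[C@@H]2[C@H](OC(=O)/C(C)=C/C)[C@@]2(C)[C@@H]1[C@](O)(C(C)C)C[C@@H]2O[Si](C)(C)C(C)(C)C | intermediate
27 | (1S,2S,4R,5S,6S,8S,9R,10R)-8,9-epoxy-2,4-dihydroxydaucane-6,10-diyl bis[(E)-2-methylbut-2-enoate] (CNP0265715.1) | C/C=C(\C)C(=O)O[C@H]1C[C@]2(C)O[C@@H]2[C@H](OC(=O)/C(C)=C/C)[C@@]2(C)[C@@H]1[C@](O)(C(C)C)C[C@@H]2O | target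

**Step count**
Total steps: 14. Longest linear sequence: 14 steps (from but-2-yn-1-ol; the other building blocks 4, 6, 10 and 25 are bought).

**Three steps most likely to fail, with fallbacks**

Step 9 (seven-membered-ring nitrile oxide cycloaddition onto a hindered trisubstituted cyclopentene; furoxan dimerisation can win). The fallback sets out from oxime 18 and comes back at isoxazoline 20. Oxime 18 is heated in degassed toluene at 170 °C in a sealed tube without any oxidant; 1,2-prototropy gives the NH-nitrone, which adds to the cyclopentene through the same tether-controlled face to give the N-unsubstituted isoxazolidine F1 (both C6 epimers). MnO2 in CH2Cl2 then dehydrogenates N–H/C6–H of F1 to give 20. This replaces the dimerisation-prone nitrile oxide by a reversible, non-dimerising dipole.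

Step 3 (iridium-catalysed coupling on a Z-trisubstituted allylic alcohol; risk of low conversion, Z/E leakage or the wrong diastereomer). The fallback sets out from alcohol 5 and comes back at diol 7. MnO2 oxidises 5 to the (Z)-enal F2. An Evans syn-aldol with the dibutylboron dienolate of (R)-4-benzyl-3-[(E)-but-2-enoyl]-1,3-oxazolidin-2-one (Bu2BOTf, Et3N, CH2Cl2, −78 °C), which reacts at its α-carbon, gives the α-vinyl aldol imide F3 and sets C10. NaOMe in MeOH gives the methyl ester F4. Fráter–Seebach alkylation of its dianion (LDA 2.2 equiv, then MeI, THF/DMPU, −78 to −20 °C) places the methyl group anti to the C10 alkoxide and gives the quaternary ester F5. LiAlH4 reduces F5 to 7.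

Step 11 (the product is a β,γ-epoxy ketone that can open by β-elimination or under the acid of step 12). The fallback sets out from isoxazoline 20 and comes back at triol 24; it changes the order so that no epoxy ketone is ever formed. The N–O bond of 20 is cleaved before epoxidation with Mo(CO)6 in MeCN/H2O at 80 °C to give the hydroxy enone-free ketone F6 (alkene intact). Me4NBH(OAc)3 reduces F6 under C4–OH direction to the ene-triol F7. VO(acac)2/t-BuOOH then epoxidises F7, the allylic C10 hydroxyl outcompeting the homoallylic C6 hydroxyl on the opposite face, to give 24.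

**Further compounds**
F1 | step 9 | (1R,2S,4R,5S,10S)-2-(tert-butyldimethylsilyloxy)-10-hydroxydauc-8-ene-fused N-unsubstituted isoxazolidine (C6–NH–O–C4; C6 epimers) | O1NC2C/C(C)=C\[C@H](O)[C@@]3(C)[C@@H]2[C@]1(C(C)C)C[C@@H]3O[Si](C)(C)C(C)(C)C
F2 | step 3 | (Z)-4-(1,3-dioxolan-2-yl)-3-methylbut-2-enal | O=C/C=C(/C)CC1OCCO1
F3 | step 3 | (4R)-4-benzyl-3-[(2R,3S,4Z)-6-(1,3-dioxolan-2-yl)-2-ethenyl-3-hydroxy-5-methylhex-4-enoyl]-1,3-oxazolidin-2-one | O=C1OC[C@@H](Cc2ccccc2)N1C(=O)[C@H](C=C)[C@@H](O)/C=C(/C)CC1OCCO1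
F4 | step 3 | methyl (2R,3S,4Z)-6-(1,3-dioxolan-2-yl)-2-ethenyl-3-hydroxy-5-methylhex-4-enoate | COC(=O)[C@H](C=C)[C@@H](O)/C=C(/C)CC1OCCO1
F5 | step 3 | methyl (2R,3S,4Z)-6-(1,3-dioxolan-2-yl)-2-ethenyl-3-hydroxy-2,5-dimethylhex-4-enoate | COC(=O)[C@](C)(C=C)[C@@H](O)/C=C(/C)CC1OCCO1
F6 | step 11 | (1R,2S,4R,5R,10S)-2-(tert-butyldimethylsilyloxy)-4,10-dihydroxydauc-8-en-6-one | O=C1C/C(C)=C\[C@H](O)[C@@]2(C)[C@@H]1[C@](O)(C(C)C)C[C@@H]2O[Si](C)(C)C(C)(C)C
F7 | step 11 | (1R,2S,4R,5S,6S,10S)-2-(tert-butyldimethylsilyloxy)dauc-8-ene-4,6,10-triol | O[C@H]1C/C(C)=C\[C@H](O)[C@@]2(C)[C@@H]1[C@](O)(C(C)C)C[C@@H]2O[Si](C)(C)C(C)(C)C
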